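All runs come from a simulation on assumed constants, and the scatter is random.

Which flask ends with the larger excess of left-handed product over right-handed product, south-east at 40 °C or north-east at 20 °C?

| setting | green | amber | south-east | north-east |
|---|---|---|---|---|
| left-handed substrate | 0.050 M | 0.20 M | 0.10 M | 0.10 M |
| right-handed substrate | 0.050 M | 0.20 M | 0.10 M | 0.10 M |
| gas | 26 mM (held) | 26 mM (held) | 26 mM (held) | 26 mM (held) |
| temperature | 25 °C | 36 °C | 40 °C | 20 °C |
| remark | run made earlier | run made earlier |  |  |
| time |  |  | 4.0 h | 4.0 h |

| run | time / h | left-handed product / % | right-handed product / % |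
|---|---|---|---|
| green | 0.833 | 2.6 | 0.2 |
| green | 3.00 | 12.9 | 0 |
| green | 4.00 | 16.6 | 2.1 |
| green | 6.00 | 25.2 | 5.3 |
| green | 10.0 | 37.7 | 7.0 |
| amber | 1.00 | 3.5 | 2.1 |
| amber | 2.00 | 6.4 | 0.9 |
| amber | 3.00 | 9.6 | 1.4 |
| amber | 4.00 | 12.4 | 2.2 |
| amber | 5.00 | 15.1 | 1.6 |

(readings scatter by 1 percentage point)

- the flask that comes out highest in excess of left-handed product over right-handed product, or "all alike" when all lie within 1.5 percentage points (south-east / north-east / all alike)
- excess of left-handed product over right-handed product at the end, south-east
- excess of left-handed product over right-handed product at the end, north-east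

Both hands meet the same coupling partner. If each takes it in proportion to its own substrate, the partner cancels from their ratio and one number remains. Each product is counted against both substrates, so I double it: green's last reading puts left-handed substrate down by 75.4% and right-handed by 14.0%. The ratio of the logarithms of what remains reads 9.30: the selectivity factor, how many times faster a left-handed molecule reacts than a right-handed one.

My first answer takes conversion as small and s as the same in both flasks: s less one over s plus one, 80.6%. Now I put conversion back. Taking amber's average pace unchanged for south-east, I estimate 48.3% of its left-handed substrate consumed; taking green's for north-east, I estimate 15.1%. Then s gives right-handed conversions of 6.85% and 1.74%, so I estimate the excess at 75.2% in south-east and 79.3% in north-east. In this estimate north-east leads by 4.1 percentage points, more than the margin.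

Is one number enough? Amber's last reading gives 11.1, but one standard deviation more right-handed product gives 6.73, so that reading does not tell amber's s from green's 9.30.

The forecast also names north-east, with 67% and 79%, holding that “the falling excess comes mainly from conversion”. Its south-east figure is lower than mine.

The flask gives north-east: south-east 68.5%, north-east 82.0%.

    coupling partner + left-handed substrate → left-handed product (k = 0.150 L mol⁻¹ min⁻¹, Ea = 49.0 kJ mol⁻¹)
    gas ⇌ coupling partner, rate k2*(csat - [coupling partner]) (kL = 0.0110 min⁻¹)
    coupling partner + right-handed substrate → right-handed product (k = 0.0130 L mol⁻¹ min⁻¹, Ea = 71.0 kJ mol⁻¹)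
    coupling partner ⇌ dormant form (K = 4.00, k = 0.00580 min⁻¹, Ea = 103 kJ mol⁻¹, ΔH = −31.0 kJ mol⁻¹)
    (constants at 20 °C)

In south-east, of the turnover up to 4.00 h, half of the step to dormant form is done by 0.932 h and half of the gas transfer by 1.93 h. At 4.00 h south-east holds 0.00501 M coupling partner beside 0.00859 M dormant form, with 62% of the left-handed and 93% of the right-handed charge remaining. These remnants read 6.48 for s in south-east, less than my 9.30, and north-east's read 11.5, more. Read at 15 h, south-east's flask keeps 2.3% of its left-handed charge; 6.48 then gives 44.1% right-handed conversion and an excess of 37.8%, and the flask stands at 37.8%.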